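The runs were generated by integration for substances that don't exist, noise included.

This flask is slow, so we reckon the loss of substrate as a straight line and treat the start as a small correction.

the same everywhere: left-handed substrate 0.018 M; right-handed substrate 0.018 M; free catalyst 1.5 mM; impurity 0.24 mM

| flask | solid reagent | racemization catalyst | remark | time |
|---|---|---|---|---|
| alpha | 0.045 M | 36 µM | the very flask that is asked about, followed so far |  |
| gamma | 0.045 M | 24 µM | run made earlier |  |
| flask | 0.0450 M | 36 µM |  | 1.0 h |

- alpha (time / min: left-handed substrate / %, right-handed substrate / %): 2.50: 50.1, 50.0; 5.00: 49.4, 49.5; 8.00: 48.7, 49.8; 10.0: 49.0, 49.6; 12.0: 48.6, 49.1; 15.0: 48.7, 49.2; 20.0: 47.5, 48.9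
- gamma (time / min: left-handed substrate / %, right-handed substrate / %): 3.00: 50.1, 50.2; 5.00: 49.8, 49.8; 8.00: 49.4, 49.9; 12.0: 48.8, 49.9; 20.0: 47.9, 48.8; 30.0: 46.7, 47.4; 40.0: 45.1, 47.1

(standard deviation of a reading: 0.3 percentage points)

- part of the left-handed substrate and right-handed substrate charged together that has reacted at 1.0 h
- excess of left-handed product over right-handed product in the product at 1.0 h
- excess of right-handed substrate over left-handed substrate among what is left of the two at 1.0 h

- free catalyst is single-handed; left-handed substrate and right-handed substrate are mirror images of each other, charged as a racemate, each of them at the stated concentration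
- solid reagent is a solid; its amount is given per volume of the solution
- the analysis behind the earlier runs scatters by 0.3 percentage points, standard deviation
- at the start none of the solid reagent is in solution
- an excess is below zero if the other one leads

We watch the total of the two substrates in slow motion. In the first instants none of the solid reagent is in solution, and alpha, the asked flask followed so far, still holds 100 % of its charge at 2.50 min, which is the full charge within the scatter.

In the middle, the two runs can be read together. At 20.0 min alpha has lost 3.60 % and gamma 3.30 %, a difference of 0.3 percentage points against a scatter of 0.3 points on each single reading. So we let gamma, the longer run, stand for the total in alpha.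

Between 20.0 min and 40.0 min, gamma's readings give the steady draw, the part of the charge reacted per hour once the line is running: 0.135 h⁻¹, a reading with its scatter. Gamma's loss of 7.80 % at 40.0 min then places the line, and the line read back to zero loss gives a lag of 5.33 min.

For the end of the asked flask, with 12.3 % reacted, 87.7 % of the substrates would still be present, so we keep the line straight. A full hour at the draw would give 13.5 %, and the lag takes off 1.2 points. Our own figure for the flask is therefore 12.3 %.

The forecast, which speaks of “a roughly zero-order process”, gives 12.5 %, slightly above our figure, with 28 % and 3.2 % for the two excesses.

The flask gives 13.2 % reacted, with excesses of 27.0 % in the product and 2.20 % in the substrate.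

    partner + free catalyst + left-handed substrate → free catalyst + left-handed product (k = 3670 L² mol⁻² min⁻¹)
    partner + free catalyst + right-handed substrate → free catalyst + right-handed product (k = 2060 L² mol⁻² min⁻¹)
    left-handed substrate + racemization catalyst ⇌ right-handed substrate + racemization catalyst, rate k3*[racemization catalyst]*[left-handed substrate] forward; the back reaction follows from the equilibrium constant (k = 1540 L mol⁻¹ min⁻¹)
    free catalyst + impurity → spent catalyst A (k = 76200 L mol⁻¹ min⁻¹)
    2 racemization catalyst → spent catalyst B (k = 1150 L mol⁻¹ min⁻¹)
    solid reagent ⇌ partner, rate k6*(cs6 - [partner]) while solid is left; crystals form when [partner] > cs6 (solubility = 2.70 mM, k = 0.0451 min⁻¹)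

We now set the draw beside the supply of partner. Partner dissolves in proportion to its gap below 2.7 mM, and at 1.00 h the asked flask makes partner 1.02 times as fast as it uses it, each step taken net, a quasi-steady state, with a gap of 1.93 mM. The neighbouring flask, charged with 9.6 × 10⁻⁴ M of impurity, holds 36.0 % of its free catalyst and 0.00126 M of partner at 1.00 h, a gap of 1.44 mM. Scaling our draw by the two gaps gives 0.101 h⁻¹, and keeping the same lag gives 9.17 % reacted; that neighbouring flask gives 9.08 %.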